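## The problem

Nortopsentin C is a 1H-imidazole carrying a 6-bromoindol-3-yl group at C4 and an unsubstituted indol-3-yl group at C2. The three heteroaromatic rings are joined only by two biaryl C–C bonds, so the synthesis is a problem of regiochemistry and of telling two nearly identical indoles apart: the bromine must end up on the indole at imidazole C4 and nowhere else. The target has no stereocentre. The only stereogenic carbon on the chosen road is the carbinol carbon of a 3-hydroxyindoline intermediate, formed as a racemate and flattened on aromatisation, so stereocontrol is not needed at any point. Three acidic N–H groups (two indole, one imidazole) must be masked, because each would be metalated or arylated in the bond-forming steps. The aryl C–Br bond is the fragile group: it rules out alkyllithium reagents, dissolving or low-valent metals and hot palladium chemistry once it is in place. The electron-rich indoles with free C2–H positions should also not meet strong electrophiles after deprotection. The feature that opens the key step is that C3a and C7a of the bromine-free indole are neighbouring carbons of a benzo ring with no other substituent. These two carbons can therefore come from symmetrical benzyne, and N1, C2 and C3 from an N-sulfonyl aminomethyl ketone attached to imidazole C2.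

## Retrosynthesis

**Unmasking (19 from 18 from 17).** The last operations cut only N–S bonds. Target 19 comes from the bis-tosyl imidazole 18 by hydroxide cleavage of the two indole N–tosyl bonds, and 18 comes from the fully protected compound 17 by acid hydrolysis of the imidazole N-sulfamoyl bond. Sulfonyl groups on all three nitrogens mean that every deprotection is a hydrolysis that cannot touch the C–Br bond. Acid goes first because it removes the sulfamoyl group alone and leaves one defined compound, 18; base first could give a mixture with and without the sulfamoyl group.

**Aromatisation (17 from 16).** The C2=C3 double bond of the bromine-free indole in 17 is traced back to loss of water from the tertiary carbinol 16. This must happen before the tosyl groups are removed: the N-tosyl group of an indoline is an ordinary, stubborn sulfonamide, whereas on an indole it is an activated one that hydroxide removes. The forward step asks only for ionisation or elimination at a tertiary benzylic carbinol with aromatisation as driving force.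

**Key disconnection (16 from 13 and 14, via 15).** In 16 the bonds N1–C7a and C3–C3a of the indoline are cut together. This removes a whole benzo ring and leaves the sulfonamido ketone 13 plus benzyne 15, released in the flask from the silyl triflate 14. The cut is placed on the bromine-free indole because its aryne partner is symmetrical. A bromine-bearing aryne would be unsymmetrical and offers no handle for placing nitrogen meta to bromine, so the bromoindole is bought intact. Compared with a cross-coupling of two finished indoles, the cut moves the second indole's construction to the stage where the imidazole and bromoindole are already joined, and it is metal-free at the point where the C–Br bond is most valuable. The forward reaction requires the sulfonamide nitrogen of 13 to capture the aryne faster than imidazole N3 does, and the aryl anion to close onto the ketone before it is protonated.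

**Acyl–imidazole bond (13 from 8 and 10, via 11 and 12).** The bond between imidazole C2 and the ketone carbon is cut. This gives the 4-(indolyl)imidazole 8, metalated at C2 as the magnesium reagent 11, and the Weinreb amide 10, used as its N-magnesium salt 12. Imidazole C2–H, flanked by N3 and the sulfamoyl-bearing N1, is the most acidic C–H in 8, so no halogen is needed at C2. Building the imidazole around a ready-made acyl group would need an unstable α-keto amidine. The forward step must leave the C–Br bond and indole C2–H untouched, which points to a hindered magnesium amide rather than an alkyllithium.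

**Weinreb amide (10 from 9).** The amide C–N bond of 10 is cut to give commercial N-tosylglycine 9. This places the nitrogen, its sulfonyl group and the future indole C2 and C3 carbons in one cheap building block.

**Indole–imidazole bond (8 from 3 and 5, via 6 and 7).** The bond between indole C3 and imidazole C4 is cut to the 3-iodoindole 3 and the 4-iodoimidazole 5. Compound 3 is used as its magnesium reagent 6 and then its zinc reagent 7. A cross-coupling fixes the regiochemistry of both rings through the position of the iodine atoms and runs near room temperature. A cyclocondensation that builds the imidazole from a haloacetylindole needs ammonia or formamide at high temperature, which an N-tosyl-3-acylindole would not survive cleanly. The forward step needs two selectivities of the same kind, iodine over bromine: once in the halogen–metal exchange and once in the oxidative addition.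

**Building blocks (3 from 1 via 2; 5 from 4).** Compound 3 results from C3 iodination and N-tosylation of commercial 6-bromoindole 1, through the unprotected iodide 2. Compound 5 results from N-sulfamoylation of commercial 4-iodoimidazole 4. Both are single operations on stock heterocycles.

## Roads not taken

**Alternative 1:** The imidazole itself is cut at C4–C5 and N3–C2. In the forward direction, t-BuOK would deprotonate the benzotriazolylmethyl imidoyl chloride A2 next to the benzotriazole. The carbanion would add to the N-tosyl aldimine A3 (C4–C5), and the sulfonamide nitrogen would close onto the imidoyl carbon with loss of chloride (N3–C2). Elimination of benzotriazole and sulfinate would give the bis-tosyl imidazole A1, which is the same compound as 18 of the chosen route.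

- Merits: the central ring is made last from two intact indoles, so the bromine position and the imidazole substitution pattern are fixed by the building blocks. The road is also clearly shorter and more convergent; A1 should be reachable in about half the steps that the chosen route needs to reach 18.
- Weak points: A2 is a moisture-sensitive imidoyl chloride whose carbanion must form beside its own electrophilic C–Cl bond. A3 is the sulfonylimine of an indole-3-carbaldehyde, a weak electrophile because the indole nitrogen donates into the imine carbon even when tosylated. t-BuOK is the kind of base that strips tosyl groups from indoles with an electron-withdrawing group at C3, and the freed indolide would attack the imidoyl chloride.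
- Comparison: three anionic events must occur in sequence on deactivated partners. The chosen plan never builds a ring under strong alkoxide base, and each of its bond-forming steps has a close relative in established practice. Alternative 1 remains ahead on step economy.

**Alternative 2:** The bromoindole is cut at N1–C2 and C3–C3a. Forward, a Larock heteroannulation of 5-bromo-2-iodoaniline A5 with the imidazol-4-yl trimethylsilyl alkyne A6 (Pd(OAc)2, LiCl, K2CO3, DMF) would give the 2-silylindole A4, the bulky silyl group ending up at indole C2.

- Merits: the bromine position is set unambiguously by a commercial aniline, and the annulation is among the most reliable indole syntheses. As a ring-forming event it is probably better secured than an aryne annulation on a 2-acylimidazole.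
- Weak points: A6 must already contain the imidazole, the other indole and an alkyne, which means two prior cross-couplings and an alkynylation on the imidazole. The annulation exposes both the C–Br bond of A5 and that of A4 to zerovalent palladium at around 100 °C. The silyl group at C2 and two SEM groups then have to be removed, with fluoride or strong acid.
- Comparison: the chosen route also exposes the C–Br bond to zerovalent palladium once, but at 50 °C and in competition with a heteroaryl iodide. Its indole-forming step uses no transition metal, and its protecting groups all leave by hydrolysis. Alternative 2 keeps the advantage of a better-precedented key step.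

**Alternative 3:** The bromine-free indole is cut at C2–C3. Forward, low-valent titanium from TiCl3 and zinc dust in refluxing dimethoxyethane would couple the ketone and formamide carbonyls of the 2-(2-formamidobenzoyl)imidazole A8 and give the indole A7 directly.

- Merits: it uses the same 2-acylimidazole logic as the chosen plan (the ketone carbon becomes indole C3), but delivers the aromatic indole with a free N–H in one step. There is no dehydration, no competition between nucleophilic nitrogens, and the benzo ring arrives as a stable anthranilic unit instead of an aryne. In these respects it is better.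
- Weak points: a strongly reducing, Lewis-acidic medium at reflux meets an aryl bromide (risk of reductive loss of bromine), a basic imidazole nitrogen that can bind titanium, and two SEM aminals that Lewis acids can open. A8 itself needs an ortho-amino aryl ketone that must be made and formylated without disturbing the bromide.
- Comparison: the step counts are about equal. The chosen plan offers a redox-neutral ring closure at room temperature that cannot touch the C–Br bond, at the cost of one extra dehydration step.

Key step: step 6

Assumption: 4-iodo-1H-imidazole, N-tosylglycine and 2-(trimethylsilyl)phenyl triflate are taken as commercial, and carbinol 16 is carried as the racemate because its only stereocentre disappears in step 7.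

## Route

Step 1
Reactants: 1 6-bromo-1H-indole
Product: 3 6-bromo-3-iodo-1-tosylindole, via 6-bromo-3-iodoindole 2 (not isolated)
Conditions: I2, KOH, DMF, rt; then TsCl, 0 °C to rt
Reagents that add atoms: iodine, II; p-toluenesulfonyl chloride, Cc1ccc(cc1)S(Cl)(=O)=O
Why: Electrophilic aromatic iodination occurs at the most nucleophilic position, C3, of the indole, and the indolide present in KOH/DMF is then N-sulfonylated in the same flask, which avoids handling the light- and acid-sensitive free 3-iodoindole.

Step 2
Reactants: 4 4-iodo-1H-imidazole
Product: 5 4-iodo-N,N-dimethylimidazole-1-sulfonamide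
Conditions: Me2NSO2Cl, Et3N, CH2Cl2, rt
Reagents that add atoms: dimethylsulfamoyl chloride, CN(C)S(Cl)(=O)=O
Why: N-Sulfonylation of the imidazole; under amine base the sulfamoyl group settles on the less hindered nitrogen remote from iodine, so the 1,4-isomer should dominate.

Step 3
Reactants: 3 6-bromo-3-iodo-1-tosylindole; 5 4-iodo-N,N-dimethylimidazole-1-sulfonamide
Product: 8 4-(6-bromo-1-tosylindol-3-yl)-N,N-dimethylimidazole-1-sulfonamide, via indol-3-ylmagnesium chloride 6 (not isolated), via indol-3-ylzinc chloride 7 (not isolated)
Conditions: 3, i-PrMgCl·LiCl, THF, −40 °C; ZnCl2, −40 °C to rt; then 5, Pd(PPh3)4 (5 mol %), THF, 50 °C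
Reagents that add atoms: none
Why: Iodine–magnesium exchange is much faster at the C3–I bond than at the C6–Br bond at −40 °C, and after transmetalation to zinc a Negishi cross-coupling joins indole C3 to imidazole C4, since zerovalent palladium inserts into the heteroaryl C–I bond of 5 well before it touches an aryl bromide at 50 °C.

Step 4
Reactants: 9 N-tosylglycine
Product: 10 N-methoxy-N-methyl-2-(tosylamino)acetamide
Conditions: MeNHOMe·HCl, EDC·HCl, HOBt, N-methylmorpholine, CH2Cl2, 0 °C to rt
Reagents that add atoms: N,O-dimethylhydroxylamine hydrochloride, CNOC.Cl
Why: Standard carbodiimide amide coupling to the Weinreb amide; the sulfonamide N–H is too weakly nucleophilic to compete with the hydroxylamine.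

Step 5
Reactants: 8 4-(6-bromo-1-tosylindol-3-yl)-N,N-dimethylimidazole-1-sulfonamide; 10 N-methoxy-N-methyl-2-(tosylamino)acetamide
Product: 13 N-{2-[4-(6-bromo-1-tosylindol-3-yl)-1-(dimethylsulfamoyl)imidazol-2-yl]-2-oxoethyl}-4-methylbenzenesulfonamide, via 2-imidazolylmagnesium chloride 11 (not isolated), via N-chloromagnesio Weinreb amide 12 (not isolated)
Conditions: 8, TMPMgCl·LiCl, THF, −20 °C; 10 pre-treated with i-PrMgCl·LiCl (THF, −20 °C) added; −20 °C to rt
Reagents that add atoms: none
Why: Directed magnesiation with the hindered amide base takes the most acidic C–H, imidazole C2 between N3 and the sulfamoyl-bearing N1, without disturbing the aryl bromide; the Weinreb ketone synthesis with the amide whose acidic N–H is masked as its magnesium salt then stops at the ketone because the chelated tetrahedral adduct survives until work-up.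

Step 6
Reactants: 13 N-{2-[4-(6-bromo-1-tosylindol-3-yl)-1-(dimethylsulfamoyl)imidazol-2-yl]-2-oxoethyl}-4-methylbenzenesulfonamide; 14 2-(trimethylsilyl)phenyl trifluoromethanesulfonate
Product: 16 racemic 3-[4-(6-bromo-1-tosylindol-3-yl)-1-(dimethylsulfamoyl)imidazol-2-yl]-1-tosylindolin-3-ol, via benzyne 15 (not isolated)
Conditions: CsF, MeCN, rt
Reagents that add atoms: none
Why: Fluoride attacks silicon of 14 and triflate departs to release benzyne 15, while fluoride (and later the product alkoxide) deprotonates the sulfonamide N–H of 13. The sulfonamide anion adds to the aryne (N1–C7a) and the resulting ortho-amino aryl anion attacks the neighbouring ketone carbon (C3–C3a) in a 5-exo-trig closure; the tertiary alkoxide is then protonated by the next molecule of 13. The closest known reaction type is the fluoride-triggered aryne annulation of N-sulfonyl α-amino ketones to 3-hydroxyindolines, here applied to a ketone that carries a heteroaryl group. The new carbinol centre at C3 forms without any controlling element, so 16 is racemic, which is irrelevant because the centre is erased in step 7. Benzyne is symmetrical, so nitrogen and carbon can only arrive on adjacent carbons and no regiochemical question arises. The step needs the sulfonamide nitrogen to outrun imidazole N3 for the aryne; N3 is flanked by the substituents at C2 and C4 and deactivated by the acyl and sulfamoyl groups, whereas the sulfonamide reacts as an anion. It also needs ring closure to beat protonation of the aryl anion, which the electron-poor 2-acylimidazole ketone, held five atoms away, should ensure. The indole N-tosyl group, the sulfamoyl group and the C–Br bond are inert to CsF in acetonitrile at room temperature.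

Step 7
Reactants: 16 racemic 3-[4-(6-bromo-1-tosylindol-3-yl)-1-(dimethylsulfamoyl)imidazol-2-yl]-1-tosylindolin-3-ol
Product: 17 4-(6-bromo-1-tosylindol-3-yl)-N,N-dimethyl-2-(1-tosylindol-3-yl)imidazole-1-sulfonamide
Conditions: TsOH·H2O (cat.), toluene, 80 °C
Reagents that add atoms: none
Why: Acid-catalysed E1 dehydration of the tertiary benzylic carbinol; only the C2 hydrogens can be lost and the gain of indole aromaticity drives the reaction, turning the robust indoline sulfonamide into a base-labile N-tosylindole.

Step 8
Reactants: 17 4-(6-bromo-1-tosylindol-3-yl)-N,N-dimethyl-2-(1-tosylindol-3-yl)imidazole-1-sulfonamide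
Product: 18 4-(6-bromo-1-tosylindol-3-yl)-2-(1-tosylindol-3-yl)-1H-imidazole
Conditions: 2 M HCl, 1,4-dioxane/H2O, 90 °C
Reagents that add atoms: none
Why: Acid hydrolysis of the N-sulfamoyl azole (protonation at N3, water attack at sulfur) is the standard removal of this group; N-tosylindoles and the aryl bromide are inert to hot aqueous acid.

Step 9
Reactants: 18 4-(6-bromo-1-tosylindol-3-yl)-2-(1-tosylindol-3-yl)-1H-imidazole
Product: 19 nortopsentin C, 4-(6-bromo-1H-indol-3-yl)-2-(1H-indol-3-yl)-1H-imidazole
Conditions: KOH, EtOH/H2O/THF, 75 °C
Reagents that add atoms: none
Why: Hydroxide attacks sulfur of both N-sulfonylindoles and expels the stabilised indolide anions (sulfonamide hydrolysis of azole-type N–S bonds); aqueous ethanol rather than methanol is used so that no methyl tosylate can form and N-methylate the freed azoles.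

## Compound list

1 | 6-bromo-1H-indole | Brc1ccc2cc[nH]c2c1 | starting material
2 | 6-bromo-3-iodo-1H-indole | Brc1ccc2c(I)c[nH]c2c1 | intermediate
3 | 6-bromo-3-iodo-1-tosylindole | Cc1ccc(cc1)S(=O)(=O)n1cc(I)c2ccc(Br)cc21 | intermediate
4 | 4-iodo-1H-imidazole | Ic1c[nH]cn1 | starting material
5 | 4-iodo-N,N-dimethylimidazole-1-sulfonamide | CN(C)S(=O)(=O)n1cnc(I)c1 | intermediate
6 | (6-bromo-1-tosylindol-3-yl)magnesium chloride | Cc1ccc(cc1)S(=O)(=O)n1cc([Mg]Cl)c2ccc(Br)cc21 | intermediate
7 | (6-bromo-1-tosylindol-3-yl)zinc chloride | Cc1ccc(cc1)S(=O)(=O)n1cc([Zn]Cl)c2ccc(Br)cc21 | intermediate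
8 | 4-(6-bromo-1-tosylindol-3-yl)-N,N-dimethylimidazole-1-sulfonamide | CN(C)S(=O)(=O)n1cnc(c1)-c1cn(S(=O)(=O)c2ccc(C)cc2)c2cc(Br)ccc12 | intermediate
9 | N-tosylglycine | Cc1ccc(cc1)S(=O)(=O)NCC(O)=O | starting material
10 | N-methoxy-N-methyl-2-(tosylamino)acetamide | Cc1ccc(cc1)S(=O)(=O)NCC(=O)N(C)OC | intermediate
11 | [4-(6-bromo-1-tosylindol-3-yl)-1-(dimethylsulfamoyl)imidazol-2-yl]magnesium chloride | CN(C)S(=O)(=O)n1c([Mg]Cl)nc(c1)-c1cn(S(=O)(=O)c2ccc(C)cc2)c2cc(Br)ccc12 | intermediate
12 | N-chloromagnesio derivative of N-methoxy-N-methyl-2-(tosylamino)acetamide | Cc1ccc(cc1)S(=O)(=O)N([Mg]Cl)CC(=O)N(C)OC | intermediate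
13 | N-{2-[4-(6-bromo-1-tosylindol-3-yl)-1-(dimethylsulfamoyl)imidazol-2-yl]-2-oxoethyl}-4-methylbenzenesulfonamide | Cc1ccc(cc1)S(=O)(=O)NCC(=O)c1nc(cn1S(=O)(=O)N(C)C)-c1cn(S(=O)(=O)c2ccc(C)cc2)c2cc(Br)ccc12 | intermediate
14 | 2-(trimethylsilyl)phenyl trifluoromethanesulfonate | C[Si](C)(C)c1ccccc1OS(=O)(=O)C(F)(F)F | starting material
15 | benzyne | C1=CC=CC#C1 | intermediate
16 | racemic 3-[4-(6-bromo-1-tosylindol-3-yl)-1-(dimethylsulfamoyl)imidazol-2-yl]-1-tosylindolin-3-ol | Cc1ccc(cc1)S(=O)(=O)N1CC(O)(c2ccccc21)c1nc(cn1S(=O)(=O)N(C)C)-c1cn(S(=O)(=O)c2ccc(C)cc2)c2cc(Br)ccc12 | intermediate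
17 | 4-(6-bromo-1-tosylindol-3-yl)-N,N-dimethyl-2-(1-tosylindol-3-yl)imidazole-1-sulfonamide | Cc1ccc(cc1)S(=O)(=O)n1cc(c2ccccc21)-c1nc(cn1S(=O)(=O)N(C)C)-c1cn(S(=O)(=O)c2ccc(C)cc2)c2cc(Br)ccc12 | intermediate
18 | 4-(6-bromo-1-tosylindol-3-yl)-2-(1-tosylindol-3-yl)-1H-imidazole | Cc1ccc(cc1)S(=O)(=O)n1cc(c2ccccc21)-c1nc(c[nH]1)-c1cn(S(=O)(=O)c2ccc(C)cc2)c2cc(Br)ccc12 | intermediate
19 | nortopsentin C, 4-(6-bromo-1H-indol-3-yl)-2-(1H-indol-3-yl)-1H-imidazole | Brc1ccc2c(-c3c[nH]c(-c4c[nH]c5ccccc45)n3)c[nH]c2c1 | target

## Step count and risks

Total step count: 9. Longest linear sequence: 7 steps (steps 1, 3, 5, 6, 7, 8, 9 from 6-bromoindole); steps 2 and 4 are one-step side branches.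

**Step 6 (key step).**
- Most likely failure: capture of the aryne by the wrong nucleophile (imidazole N3, or the imidazole nitrogen after fluoride-induced loss of the sulfamoyl group), or protonation of the aryl anion before it closes onto the ketone. Either would give N-arylated open-chain material in place of the indoline, because a heteroaryl ketone next to a sulfonylated azole nitrogen has not been put through this annulation.
- Fallback: abandon the annulation and attach a ready-made indole. Starting from 8, magnesiation as in step 5 gives 11, and ZnCl2 converts it into [4-(6-bromo-1-tosylindol-3-yl)-1-(dimethylsulfamoyl)imidazol-2-yl]zinc chloride F1. Negishi coupling (Pd(PPh3)4, THF, 60 °C) with 3-iodo-1-tosylindole F2, a known compound obtainable from the parent heterocycle by the procedure of step 1, should give 17 directly. The route is rejoined at 17, and 13 and 16 are bypassed.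

**Step 5.**
- Most likely failure: incomplete acyl transfer, because the N-magnesiated amide 12 is an anionic and therefore deactivated electrophile. Partial deprotonation at indole C2 in place of imidazole C2 is a second possibility.
- Fallback: separate the C–C from the C–N bond formation. Starting from 8 by way of 11, acylation with 2-chloro-N-methoxy-N-methylacetamide, which has no acidic N–H, should give the chloromethyl ketone 2-(chloroacetyl)-4-(6-bromo-1-tosylindol-3-yl)-N,N-dimethylimidazole-1-sulfonamide F3. Displacement of chloride with an excess of p-toluenesulfonamide and K2CO3 in DMF then gives 13, where the route is rejoined.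

**Step 3.**
- Most likely failure: loss of halogen selectivity, namely oxidative addition into the C6–Br bond of 7 or of 8, leading to oligomerisation, or protonation of the organometallic before coupling.
- Fallback: build the imidazole by cyclocondensation, with no palladium.
  - Starting from 1, C3 acylation with chloroacetyl chloride and pyridine in toluene at 60 °C gives 6-bromo-3-(chloroacetyl)-1H-indole F4.
  - Heating F4 in formamide at 170 °C (Bredereck imidazole synthesis) gives 4-(6-bromo-1H-indol-3-yl)-1H-imidazole F5.
  - Me2NSO2Cl and Et3N sulfamoylate only the imidazole, giving 4-(6-bromo-1H-indol-3-yl)-N,N-dimethylimidazole-1-sulfonamide F6.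
  - NaH and TsCl in THF then tosylate the indole nitrogen and give 8, where the route is rejoined.

**Step 7.**
- Most likely failure: slow ionisation of the carbinol, because the developing C3 cation sits beside an electron-poor imidazole that is partly protonated by the acid. Prolonged heating would then begin to hydrolyse the sulfamoyl group.
- Fallback: replace ionisation by a base-induced elimination. Starting from 16, MsCl and Et3N in CH2Cl2 (mesylation through sulfene) give the tertiary mesylate 3-[4-(6-bromo-1-tosylindol-3-yl)-1-(dimethylsulfamoyl)imidazol-2-yl]-1-tosylindolin-3-yl methanesulfonate F7. DBU then removes a C2 proton in an E2 elimination and gives 17, where the route is rejoined.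

Further compounds

F1 | step 6 | [4-(6-bromo-1-tosylindol-3-yl)-1-(dimethylsulfamoyl)imidazol-2-yl]zinc chloride | CN(C)S(=O)(=O)n1c([Zn]Cl)nc(c1)-c1cn(S(=O)(=O)c2ccc(C)cc2)c2cc(Br)ccc12
F2 | step 6 | 3-iodo-1-tosylindole | Cc1ccc(cc1)S(=O)(=O)n1cc(I)c2ccccc21
F3 | step 5 | 2-(chloroacetyl)-4-(6-bromo-1-tosylindol-3-yl)-N,N-dimethylimidazole-1-sulfonamide | ClCC(=O)c1nc(cn1S(=O)(=O)N(C)C)-c1cn(S(=O)(=O)c2ccc(C)cc2)c2cc(Br)ccc12
F4 | step 3 | 6-bromo-3-(chloroacetyl)-1H-indole | ClCC(=O)c1c[nH]c2cc(Br)ccc12
F5 | step 3 | 4-(6-bromo-1H-indol-3-yl)-1H-imidazole | Brc1ccc2c(c[nH]c2c1)-c1c[nH]cn1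
F6 | step 3 | 4-(6-bromo-1H-indol-3-yl)-N,N-dimethylimidazole-1-sulfonamide | CN(C)S(=O)(=O)n1cnc(c1)-c1c[nH]c2cc(Br)ccc12
F7 | step 7 | 3-[4-(6-bromo-1-tosylindol-3-yl)-1-(dimethylsulfamoyl)imidazol-2-yl]-1-tosylindolin-3-yl methanesulfonate | Cc1ccc(cc1)S(=O)(=O)N1CC(OS(C)(=O)=O)(c2ccccc21)c1nc(cn1S(=O)(=O)N(C)C)-c1cn(S(=O)(=O)c2ccc(C)cc2)c2cc(Br)ccc12
A1 | alternative 1 | 4-(6-bromo-1-tosylindol-3-yl)-2-(1-tosylindol-3-yl)-1H-imidazole | Cc1ccc(cc1)S(=O)(=O)n1cc(-c2c[nH]c(n2)-c2cn(S(=O)(=O)c3ccc(C)cc3)c3ccccc23)c2ccc(Br)cc21
A2 | alternative 1 | N-(benzotriazol-1-ylmethyl)-1-tosylindole-3-carboximidoyl chloride | ClC(=NCn1nnc2ccccc12)c1cn(S(=O)(=O)c2ccc(C)cc2)c2ccccc12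
A3 | alternative 1 | N-[(6-bromo-1-tosylindol-3-yl)methylidene]-4-methylbenzenesulfonamide | Cc1ccc(cc1)S(=O)(=O)N=Cc1cn(S(=O)(=O)c2ccc(C)cc2)c2cc(Br)ccc12
A4 | alternative 2 | 6-bromo-3-[1-SEM-2-(1-SEM-indol-3-yl)imidazol-4-yl]-2-(trimethylsilyl)-1H-indole | C[Si](C)(C)c1[nH]c2cc(Br)ccc2c1-c1cn(COCC[Si](C)(C)C)c(n1)-c1cn(COCC[Si](C)(C)C)c2ccccc12
A5 | alternative 2 | 5-bromo-2-iodoaniline | Nc1cc(Br)ccc1I
A6 | alternative 2 | 1-SEM-2-(1-SEM-indol-3-yl)-4-[(trimethylsilyl)ethynyl]imidazole | C[Si](C)(C)C#Cc1cn(COCC[Si](C)(C)C)c(n1)-c1cn(COCC[Si](C)(C)C)c2ccccc12
A7 | alternative 3 | 6-bromo-1-SEM-3-[2-(1H-indol-3-yl)-1-SEM-imidazol-4-yl]indole | c1ccc2c(c1)[nH]cc2-c1nc(cn1COCC[Si](C)(C)C)-c1cn(COCC[Si](C)(C)C)c2cc(Br)ccc12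
A8 | alternative 3 | N-{2-[4-(6-bromo-1-SEM-indol-3-yl)-1-SEM-imidazole-2-carbonyl]phenyl}formamide | O=CNc1ccccc1C(=O)c1nc(cn1COCC[Si](C)(C)C)-c1cn(COCC[Si](C)(C)C)c2cc(Br)ccc12
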